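Partner stands to substrate at 0.800 equiv, less than one to one, so partner is the smaller charge of the first step.

    substrate + partner → intermediate A (k1 = 1.21 M⁻¹ min⁻¹, Ea1 = 59.0 kJ mol⁻¹)
    second reagent + intermediate A → intermediate B (k2 = 0.173 M⁻¹ min⁻¹, Ea2 = 69.0 kJ mol⁻¹)
    third reagent + intermediate B → target (k3 = 0.0955 M⁻¹ min⁻¹, Ea3 = 78.0 kJ mol⁻¹)
    intermediate B + capture agent → trapped intermediate (k4 = 4.58 M⁻¹ min⁻¹, Ea4 = 69.0 kJ mol⁻¹)
    substrate + second reagent → side product (k5 = 0.119 M⁻¹ min⁻¹, Ea5 = 66.0 kJ mol⁻¹)
    (constants at 35 °C)

| setting | delta | theta | eta | beta |
|---|---|---|---|---|
| substrate | 0.22 M | 0.22 M | 0.22 M | 0.22 M |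
| partner | 0.800 equiv | 0.800 equiv | 0.800 equiv | 0.800 equiv |
| second reagent | 1.10 equiv | 1.10 equiv | 1.10 equiv | 1.10 equiv |
| third reagent | 2.00 equiv | 2.00 equiv | 2.00 equiv | 2.00 equiv |
| capture agent | 4.40 mM | 4.40 mM | 4.40 mM | 4.40 mM |
| time | 1.5 h | 1.5 h | 1.5 h | 1.5 h |
| remark | at −25 °C until 50 min, from then on at 35 °C |  |  |  |
| temperature |  | −25 °C | 35 °C | 5 °C |

- the flask with the highest amount of intermediate A, in percent of the substrate charged ("all alike" if they lie within 1.5 percentage points) (delta / theta / eta / beta / all alike)
- final intermediate A, as a percentage of the substrate charged, in delta
- final intermediate A, as a percentage of the substrate charged, in theta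
- final intermediate A, as a percentage of the substrate charged, in eta
- final intermediate A, as a percentage of the substrate charged, in beta

- at 35 °C the constants are as listed, elsewhere as the activation energies make them

The reckoning here starts from the balance of partner. Partner falls at the constant of the first step times c(substrate) times c(partner). With the side step set aside, substrate and partner fall together, so the balance integrates exactly. At −25 °C the first step has the constant 0.00462 M⁻¹ min⁻¹, and theta has 0.0915 as its product with charged c(substrate) and time. This product is the coupling number N. With r the partner ratio and E = exp((1 − r)N), the share of substrate passed into intermediate A is x = r(E − 1)/(E − r). A second product, the drain number, takes the constant of the second step times charged c(second reagent) times time.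

The rows of the reckoning read as follows.

Theta has x = 6.76% and a drain number of 0.00560, far smaller than N. So theta should hold about x.

Beta has N = 2.00, x = 56.9% and a drain number of 0.206. Intermediate A stands on average about half the run, so beta should keep about 51.3%.

Delta, cold and then hot, has N = 10.7 and x = 77.9%. Eta has N = 24.0 and x = 79.9%. Their drain numbers are 1.67 for the hot stretch of delta and 3.77 for eta. Both exceed 1, and there c(second reagent) falls as it works, so the reckoning stops at an order: eta below delta, since its drain is larger. It commits to beta as the highest, whose drain is smaller than in those two and whose figure is above that of theta.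

The forecast names beta, with 32% in delta, 6.7% in theta, 19% in eta and 48% in beta, on the ground that “at 5 °C it builds up well while its onward reaction with the second reagent stays slow”. Its beta figure lies below the reckoning's.

The simulation gives beta, with 31.3% in delta, 6.73% in theta, 17.4% in eta and 48.4% in beta. The first place changes with time: after 15.0 h, ten times as long, theta holds 38.2% against 27.7% in beta. At the asked time theta holds 6.73% against the reckoned 6.76%. The neighbour of theta, with 0.55 M of substrate, has N = 0.229, which gives x = 15.2%. That neighbour holds 15.0% of intermediate A at the end, with 81% of its partner left.

All constants come from no measurement; the result is computed.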